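## Structural features

The target 13 is (S)-13-hydroxy-1-(2,4,6-trihydroxyphenyl)hexadecan-1-one, an acylphloroglucinol in which one benzene ring is joined through the ketone carbon C1 to an unbranched sixteen-carbon chain. C2 to C12 are eleven plain methylenes, C13 carries the only stereocentre, a secondary alcohol of (S) configuration, and C14 to C16 form a propyl end group, so no stereocentre has a neighbour. The fragile part is the electron-rich trihydroxyarene: its phenols quench organometallic reagents, the ring is easily oxidised, and its two free ring positions are open to electrophiles. The C1 ketone, hydrogen-bonded to two ortho hydroxyls, is comparatively inert. The real difficulty is the absolute configuration at C13, which lies twelve atoms from the nearest functional group and is flanked by a propyl group and a long n-alkyl chain of very similar shape. A second difficulty is the 1,13 relationship of the two oxygenated carbons, which matches no natural pairing of polar synthons. The key step exploits the fact that C1 with the nine methylenes C2 to C10 is a cyclodecane ring cut open at the C1–C10 bond: opening of a 1-arylcyclodecanol leaves the aryl ketone at C1 and a radical at C10, and the remaining carbons C11 to C16, with oxygen already on C13, are those of hex-1-en-3-one.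

## Logic of the disconnections

13 to 12. The three phenolic hydroxyls of 13 are traced back to aryl methoxymethyl acetals, so the bonds cut in the forward direction are the three O–CH2 bonds of 12. The cut is placed there because free phenols would protonate the organometallic species and interfere with the single-electron oxidation used earlier, and because the same acetal oxygens direct the metalation. No skeletal simplification results, but every earlier step becomes feasible. The forward step must be an acid treatment mild enough to leave the C13 carbinol and its configuration untouched.

12 to 11. The C13–H bond is removed and the stereocentre becomes a carbonyl. A C13 carbonyl is exactly what a conjugate radical addition leaves behind, so this prepares the main disconnection and means that no stereocentre has to survive the radical step. The demand on the forward step is severe: hydride must reach one face of a carbonyl whose two arms are a three-carbon and a twelve-carbon chain, and the C1 carbonyl must not react.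

11 to 6 and 7. The C10–C11 bond is cut and C10 is reconnected to C1, so that the C1 carbonyl becomes the carbinol carbon of a ten-membered ring. The 1,13-dioxygen pattern has no polar logic, whereas a radical at C10 and an electron-poor alkene at C11 fit naturally. The gain is large: all sixteen chain carbons come from two purchasable pieces, 3 and 7, and the symmetry of the ring means that either ring bond at the carbinol gives the same product. The forward step must generate an oxygen-centred radical from a hindered tertiary alcohol, let it fragment faster than it abstracts hydrogen, and trap the resulting primary radical with 7 before it is quenched.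

6 to 2 and 3 (through 4 and 5). The bond between the aromatic carbon and the carbinol carbon is cut. The position between two acetal oxygens of 2 is its most acidic site and all three such positions are equivalent, so metalation gives a single nucleophile. The forward step must make a doubly ortho-substituted aryl metal add to an enolisable medium-ring carbonyl, which calls for a weakly basic, oxophilic organometallic such as 5.

2 to 1. The three O–CH2 bonds are cut, which leads back to 1. The forward step must alkylate on oxygen and not on the ring carbons, and must go to completion at all three positions.

## Other disconnections considered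

Alternative 1: The cut is the C13–C14 bond, with the C13 oxygen traced back to a boronic ester. In the forward direction 13-[(tert-butyldimethylsilyl)oxy]tridecyl N,N-diisopropylcarbamate A1 would be deprotonated at its oxygen-bearing carbon by sec-butyllithium and (−)-sparteine. The (S)-configured lithiated carbamate would capture 4,4,5,5-tetramethyl-2-propyl-1,3,2-dioxaborolane A2 with retention at carbon. In the boronate the propyl group of A2 would shift from boron to carbon with loss of the carbamate and inversion at carbon. This makes the C13–C14 bond and gives (S)-tert-butyldimethyl{[13-(4,4,5,5-tetramethyl-1,3,2-dioxaborolan-2-yl)hexadecyl]oxy}silane A3. Oxidation of the C–B bond of A3 with retention would give the (S)-alcohol.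
- In favour: C13 is set by a reagent-controlled choice between two enantiotopic hydrogens and a stereospecific migration. It does not depend on telling propyl from a long chain, and on this point the alternative is better than the chosen plan.
- Against: it needs a stoichiometric chiral diamine and an organolithium at −78 °C, and the thirteen-carbon diol behind A1 is not a commodity. The product A3 contains no part of the arene. Turning its silyloxy end into the acylphloroglucinol would need protection of the new alcohol, desilylation, oxidation, aryl-metal addition, a second oxidation and deprotection.
- Comparison: on structure it keeps the sensitive arene out of the key step but builds the chain linearly. On mechanism it is a closed-shell, well-understood sequence with fewer competing pathways than a radical relay. On step economy it needs about ten steps against five and is clearly worse.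

Alternative 2: The cut is again C13–C14, but the three carbons arrive as an allyl group and C13 starts at the alcohol oxidation level. 13-Hydroxy-1-[2,4,6-tris(benzyloxy)phenyl]tridecan-1-one A4 would be dehydrogenated at its primary alcohol by the ortho-cyclometallated iridium π-allyl benzoate complex that assembles in the flask from [Ir(cod)Cl]2, a single enantiomer of BINAP, 4-chloro-3-nitrobenzoic acid, Cs2CO3 and allyl acetate A5. The transient aldehyde would be allylated by the allyl unit of A5 through a closed transition state to give (R)-13-hydroxy-1-[2,4,6-tris(benzyloxy)phenyl]hexadec-15-en-1-one A6. The (R) descriptor of A6 corresponds to the (S) target, since only the ligand priorities change when the alkene is saturated.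
- In favour: face selection at an aldehyde (hydrogen against alkyl) is intrinsically larger than between two n-alkyl groups, so enantiocontrol should be more dependable than in the chosen reduction; here the alternative is better. No separate oxidation is needed, and the donor A5 is a cheap, bench-stable liquid. One hydrogenation over Pd/C would saturate the alkene and remove the three benzyl ethers together, so the endgame after the stereo-defining step is one step, equal to the chosen plan.
- Against: the substrate A4 must first be assembled. That means benzylation of a phenol prone to C-alkylation and acylation with a thirteen-carbon ω-oxygenated chain, about four steps from a long-chain acid that is itself not cheap.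
- Comparison: on structure the chain is carried linearly, not joined from two simple fragments. On mechanism it is a two-electron, stereochemically well-defined process against a photochemical radical cascade. On step economy it needs roughly six to seven steps against five, slightly worse, but with lower stereochemical risk.

Alternative 3: The cut is the C1–C2 bond, with the aryl ketone traced back to an aldehyde C–H bond and a terminal alkene. 2-Hydroxy-4,6-bis(methoxymethoxy)benzaldehyde A7 would bind through its free ortho hydroxyl to the rhodium catalyst formed from [Rh(cod)OMe]2 and a phosphoramidite ligand. After insertion of the metal into the aldehyde C–H bond, the alkene of (S)-pentadec-14-en-4-ol A8 would insert so that the acyl group ends up on its unsubstituted carbon. Reductive elimination would give the linear ketone (S)-13-hydroxy-1-[2-hydroxy-4,6-bis(methoxymethoxy)phenyl]hexadecan-1-one A9. Mild acid would then convert A9 into the target.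
- In favour: the stereocentre of A8 would come from an enantiopure terminal epoxide opened by an alkenylmagnesium bromide with catalytic CuI. C13 is then secured before the key step with no selectivity question, which is better than the chosen plan. The hydroacylation is fully atom-economic, equal to the chosen key step. The route is convergent, about four to five steps with a longest linear sequence of three, which is equal or slightly better on step economy.
- Against: the aldehyde of A7 has two ortho oxygen substituents, which slows alkene insertion relative to decarbonylation. Linear against branched selectivity with an unactivated 1-alkene depends strongly on the ligand. Chain-walking of the alkene and coordination of the free C13 hydroxyl are further risks.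
- Comparison: on structure both plans join an aromatic piece to an aliphatic piece in one bond-forming event. On mechanism the uncertainty shifts from radical generation and capture to regioselectivity at a hindered acyl metal hydride. Overall the alternative is a serious competitor whose main weakness is the hindered aldehyde.

Key step: step 3

Assumption: the ketoreductase of step 4 is taken to be a Prelog-selective, NADPH-dependent enzyme chosen from a commercial screening panel; no particular catalogue enzyme is presupposed.

## Route

Step 1
Reactants: 1 phloroglucinol (benzene-1,3,5-triol)
Product: 2 1,3,5-tris(methoxymethoxy)benzene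
Conditions: NaH, MOMCl, DMF, 0 °C to rt
Reagents that add atoms: chloromethyl methyl ether, COCCl
Why: Williamson-type O-alkylation (methoxymethyl ether formation); the hard, oxocarbenium-like electrophile in a polar aprotic solvent should attack the phenoxide oxygens and not the ring carbons, and the threefold symmetry allows only one fully protected product.

Step 2
Reactants: 2 1,3,5-tris(methoxymethoxy)benzene; 3 cyclodecanone
Product: 6 1-[2,4,6-tris(methoxymethoxy)phenyl]cyclodecan-1-ol, via aryllithium 4 (not isolated), via arylcerium dichloride 5 (not isolated)
Conditions: n-BuLi, THF, 0 °C; anhydrous CeCl3, THF, −78 °C; 3, −78 °C to 0 °C; sat. aq. NH4Cl; chromatography on Et3N-deactivated silica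
Reagents that add atoms: none
Why: Directed ortho-metalation removes the proton between two chelating acetal oxygens of 2, all such positions being equivalent, so 4 forms as one regioisomer. Transmetalation to the weakly basic, oxophilic organocerium 5 suppresses enolisation of 3 and should let the hindered aryl group add to the sluggish medium-ring carbonyl (organocerium 1,2-addition).

Step 3
Reactants: 6 1-[2,4,6-tris(methoxymethoxy)phenyl]cyclodecan-1-ol; 7 hex-1-en-3-one
Product: 11 1-[2,4,6-tris(methoxymethoxy)phenyl]hexadecane-1,13-dione, via alkoxy radical 8 (not isolated), via C10 alkyl radical 9 (not isolated), via α-keto radical 10 (not isolated)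
Conditions: [Ir(dF(CF3)ppy)2(5,5'-d(CF3)bpy)]PF6 (2 mol %), 2,4,6-collidine (2 equiv), 7 (3 equiv), degassed CH2Cl2, blue LEDs, rt
Reagents that add atoms: none
Why: The photoexcited trivalent iridium complex should take one electron from the trialkoxyarene of 6, and collidine, hydrogen-bonded to the tertiary O–H, removes the proton as the hole moves from the ring to oxygen, giving alkoxy radical 8 and the divalent iridium complex. β-Scission of 8 breaks either of the two equivalent ring bonds at the carbinol carbon (C1–C2 or C1–C10), releases the transannular strain of the ten-membered ring and leaves the aryl ketone with primary radical 9 at C10; no ring is closed in this step, one is opened. Nucleophilic 9 adds to the unsubstituted CH2 terminus of the electron-poor alkene 7 (Giese addition), forming the C10–C11 bond and α-keto radical 10. The divalent iridium complex reduces 10 and collidinium protonates the resulting enolate, which returns both catalyst and base and makes the step redox-neutral. The closest known reaction type is the photocatalytic proton-coupled electron transfer ring opening of 1-arylcycloalkanols with capture of the distal radical by an electron-poor alkene; the ten-membered ring and the doubly ortho-substituted arene extend its substrate range. No stereocentre is formed, and the symmetry of the ring removes any question of which bond breaks. Fragmentation of 8 must outrun 1,5- and transannular hydrogen abstraction, which the fully substituted carbinol carbon, the ketone-forming driving force and the ring strain favour, and 9 must reach the alkene before it abstracts hydrogen, which the excess of 7 and the absence of any thiol or other hydrogen-atom donor secure. Mono-addition is favoured because electrophilic 10 adds only slowly to a second electron-poor alkene while its reduction is fast.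

Step 4
Reactants: 11 1-[2,4,6-tris(methoxymethoxy)phenyl]hexadecane-1,13-dione
Product: 12 (S)-13-hydroxy-1-[2,4,6-tris(methoxymethoxy)phenyl]hexadecan-1-one
Conditions: ketoreductase (Prelog-selective, NADPH-dependent), NADP+ (cat.), i-PrOH, phosphate buffer pH 7 with DMSO co-solvent, 30 °C
Reagents that add atoms: none
Why: Biocatalytic asymmetric ketone reduction following the Prelog rule: NADPH delivers hydride to the Re face of the C13 carbonyl when propyl sits in the small pocket and the aroyl-terminated chain in the large one, which gives the (S)-carbinol, with isopropanol regenerating the cofactor. The C1 ketone, shielded by two ortho acetal groups, should be too hindered to enter the active site.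

Step 5
Reactants: 12 (S)-13-hydroxy-1-[2,4,6-tris(methoxymethoxy)phenyl]hexadecan-1-one
Product: 13 (S)-13-hydroxy-1-(2,4,6-trihydroxyphenyl)hexadecan-1-one
Conditions: HCl, MeOH, 40 °C
Reagents that add atoms: none
Why: Acid-catalysed acetal cleavage (methoxymethyl ether removal), with methanol in large excess trapping the methoxymethyl cation as dimethoxymethane and keeping it away from the nucleophilic ring. The unactivated C13 secondary alcohol cannot ionise under these conditions, so its configuration should be retained.

## Compound list

1 | phloroglucinol (benzene-1,3,5-triol) | Oc1cc(O)cc(O)c1 | starting material
2 | 1,3,5-tris(methoxymethoxy)benzene | COCOc1cc(OCOC)cc(OCOC)c1 | intermediate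
3 | cyclodecanone | O=C1CCCCCCCCC1 | starting material
4 | [2,4,6-tris(methoxymethoxy)phenyl]lithium | [Li]c1c(OCOC)cc(OCOC)cc1OCOC | intermediate
5 | dichloro[2,4,6-tris(methoxymethoxy)phenyl]cerium | Cl[Ce](Cl)c1c(OCOC)cc(OCOC)cc1OCOC | intermediate
6 | 1-[2,4,6-tris(methoxymethoxy)phenyl]cyclodecan-1-ol | COCOc1cc(OCOC)c(C2(O)CCCCCCCCC2)c(OCOC)c1 | intermediate
7 | hex-1-en-3-one | CCCC(=O)C=C | starting material
8 | 1-[2,4,6-tris(methoxymethoxy)phenyl]cyclodecan-1-yloxyl radical | COCOc1cc(OCOC)c(C2([O])CCCCCCCCC2)c(OCOC)c1 | intermediate
9 | 10-oxo-10-[2,4,6-tris(methoxymethoxy)phenyl]decyl radical | [CH2]CCCCCCCCC(=O)c1c(OCOC)cc(OCOC)cc1OCOC | intermediate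
10 | 1,13-dioxo-1-[2,4,6-tris(methoxymethoxy)phenyl]hexadecan-12-yl radical | CCCC(=O)[CH]CCCCCCCCCCC(=O)c1c(OCOC)cc(OCOC)cc1OCOC | intermediate
11 | 1-[2,4,6-tris(methoxymethoxy)phenyl]hexadecane-1,13-dione | CCCC(=O)CCCCCCCCCCCC(=O)c1c(OCOC)cc(OCOC)cc1OCOC | intermediate
12 | (S)-13-hydroxy-1-[2,4,6-tris(methoxymethoxy)phenyl]hexadecan-1-one | CCC[C@H](O)CCCCCCCCCCCC(=O)c1c(OCOC)cc(OCOC)cc1OCOC | intermediate
13 | (S)-13-hydroxy-1-(2,4,6-trihydroxyphenyl)hexadecan-1-one | CCC[C@H](O)CCCCCCCCCCCC(=O)c1c(O)cc(O)cc1O | target

## Step count and least certain steps

Total step count: 5. Longest linear sequence: 5 steps (1 to 2 to 6 to 11 to 12 to 13); 3 and 7 are purchased and enter at steps 2 and 3.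

Step 3 (key step).
- What may go wrong: back electron transfer may outpace deprotonation of the crowded, internally hydrogen-bonded O–H, so that 8 is generated inefficiently. Transannular or 1,5-hydrogen abstraction within 8 may compete with β-scission. Premature hydrogen abstraction by 9, or repeated addition of 10 to further 7, would erode the yield.
- Fallback: a polar construction of the same chain that needs neither the ring nor a radical; it sets out from 2 and comes back at 11. Commercial 11-bromoundecanoic acid would be condensed with N,O-dimethylhydroxylamine hydrochloride (carbodiimide coupling) to give 11-bromo-N-methoxy-N-methylundecanamide F1. Aryllithium 4, generated from 2 as in step 2, would be acylated by F1 at −78 °C (Weinreb ketone synthesis), a temperature at which attack on the primary bromide should be negligible, to give 11-bromo-1-[2,4,6-tris(methoxymethoxy)phenyl]undecan-1-one F2. The bromide F2 would alkylate commercial ethyl 3-oxohexanoate (K2CO3, NaI, DMF) to give ethyl 2-butanoyl-13-oxo-13-[2,4,6-tris(methoxymethoxy)phenyl]tridecanoate F3. Krapcho dealkoxycarbonylation of F3 (LiCl, wet DMSO, 150 °C), which is neutral and leaves the acetals intact, would then give 11.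

Step 4.
- What may go wrong: poor discrimination between the propyl arm and the long chain in the enzyme pockets would give low enantioselectivity. Slow turnover is also possible because the very lipophilic substrate partitions poorly into the aqueous phase.
- Fallback: make the C13–C14 bond and the stereocentre together by catalytic asymmetric alkylation of an aldehyde; it sets out from 6 and comes back at 12. Ring opening of 6 under the conditions of step 3 with acrolein in place of 7 should give 13-oxo-13-[2,4,6-tris(methoxymethoxy)phenyl]tridecanal F4. Addition of dipropylzinc to F4 with Ti(OiPr)4 and catalytic (1R,2R)-1,2-bis(trifluoromethanesulfonamido)cyclohexane in toluene at −20 °C should transfer propyl to the Si face of the aldehyde, by analogy with the (S)-selective ethylation of aldehydes under this ligand, and give 12. The face selection here is between hydrogen and alkyl, and the hindered C1 ketone should not react with the dialkylzinc.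

Step 2.
- What may go wrong: enolisation of 3 may compete with addition, because a ten-membered ketone resists rehybridisation to sp3 (added transannular strain) and the nucleophile is doubly ortho-substituted. Acid-promoted dehydration of the electron-rich tertiary benzylic alcohol during work-up or chromatography is also possible.
- Fallback: give up the ring and generate radical 9 from a halide instead; it sets out from 2 and comes back at 11. Commercial 10-bromodecanoic acid would be converted into 10-bromo-N-methoxy-N-methyldecanamide F5. Aryllithium 4, generated from 2, would be acylated by F5 at −78 °C to give 10-bromo-1-[2,4,6-tris(methoxymethoxy)phenyl]decan-1-one F6. Bromine abstraction from F6 by the silyl radical of (Me3Si)3SiH (AIBN, toluene, 80 °C, slow addition) in the presence of 7 would give 9, and Giese addition with hydrogen transfer from the silane would give 11.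

## Further compounds

F1 | step 3 | 11-bromo-N-methoxy-N-methylundecanamide | CON(C)C(=O)CCCCCCCCCCBr
F2 | step 3 | 11-bromo-1-[2,4,6-tris(methoxymethoxy)phenyl]undecan-1-one | BrCCCCCCCCCCC(=O)c1c(OCOC)cc(OCOC)cc1OCOC
F3 | step 3 | ethyl 2-butanoyl-13-oxo-13-[2,4,6-tris(methoxymethoxy)phenyl]tridecanoate | CCCC(=O)C(C(=O)OCC)CCCCCCCCCCC(=O)c1c(OCOC)cc(OCOC)cc1OCOC
F4 | step 4 | 13-oxo-13-[2,4,6-tris(methoxymethoxy)phenyl]tridecanal | O=CCCCCCCCCCCCC(=O)c1c(OCOC)cc(OCOC)cc1OCOC
F5 | step 2 | 10-bromo-N-methoxy-N-methyldecanamide | CON(C)C(=O)CCCCCCCCCBr
F6 | step 2 | 10-bromo-1-[2,4,6-tris(methoxymethoxy)phenyl]decan-1-one | BrCCCCCCCCCC(=O)c1c(OCOC)cc(OCOC)cc1OCOC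
A1 | alternative 1 | 13-[(tert-butyldimethylsilyl)oxy]tridecyl N,N-diisopropylcarbamate | CC(C)N(C(C)C)C(=O)OCCCCCCCCCCCCCO[Si](C)(C)C(C)(C)C
A2 | alternative 1 | 4,4,5,5-tetramethyl-2-propyl-1,3,2-dioxaborolane | CCCB1OC(C)(C)C(C)(C)O1
A3 | alternative 1 | (S)-tert-butyldimethyl{[13-(4,4,5,5-tetramethyl-1,3,2-dioxaborolan-2-yl)hexadecyl]oxy}silane | CCC[C@H](B1OC(C)(C)C(C)(C)O1)CCCCCCCCCCCCO[Si](C)(C)C(C)(C)C
A4 | alternative 2 | 13-hydroxy-1-[2,4,6-tris(benzyloxy)phenyl]tridecan-1-one | OCCCCCCCCCCCCC(=O)c1c(OCc2ccccc2)cc(OCc2ccccc2)cc1OCc3ccccc3
A5 | alternative 2 | allyl acetate (prop-2-en-1-yl acetate) | CC(=O)OCC=C
A6 | alternative 2 | (R)-13-hydroxy-1-[2,4,6-tris(benzyloxy)phenyl]hexadec-15-en-1-one | C=CC[C@H](O)CCCCCCCCCCCC(=O)c1c(OCc2ccccc2)cc(OCc2ccccc2)cc1OCc3ccccc3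
A7 | alternative 3 | 2-hydroxy-4,6-bis(methoxymethoxy)benzaldehyde | COCOc1cc(O)c(C=O)c(OCOC)c1
A8 | alternative 3 | (S)-pentadec-14-en-4-ol | CCC[C@H](O)CCCCCCCCCC=C
A9 | alternative 3 | (S)-13-hydroxy-1-[2-hydroxy-4,6-bis(methoxymethoxy)phenyl]hexadecan-1-one | CCC[C@H](O)CCCCCCCCCCCC(=O)c1c(O)cc(OCOC)cc1OCOC
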